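**Strategy**

Everything rests on the C9–C10 bond. The quaternary C10 joined to C9 in ring B (C5–C10), next to the C6 ketone and the C7=C8 alkene (a C7 enol derivative one step back), is the product pattern of a [3,3] shift. An anionic oxy-Cope rearrangement of a bicyclo[2.2.2]octenol breaks C2–C7, forms C9–C10, uncovers ring B as a cis-decalin, sets C9 and C10, and leaves a C7 enolate that is trapped as its triflate, all in one operation. The precursor is the C7 tertiary carbinol of a creosol-derived bicyclo[2.2.2]oct-5-en-2-one (C1=C10 alkene bridge, C6 dimethyl ketal, C4 gem-dimethyl, C3 1-phenylethyl ether) bearing a (Z)-C8=C9 alkenyl group with a C11 benzyl ether.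

Key step: step 7

Assumption: drimane atom numbers are used for all intermediates, bicyclic ones included; the facial bias of the 1-phenylethyl group in step 5 is taken to be moderate, the unwanted diastereomer is removed by chromatography, and the enantiomer of the alcohol used in step 1 is chosen to deliver 11.

**Route**

Step 1
Reactants: 1 1-phenylethanol as a single enantiomer; 2 3-chloro-2-methylprop-1-ene
Product: 3 [1-(2-methylprop-2-en-1-yloxy)ethyl]benzene
Conditions: NaH, n-Bu4NI (cat.), THF/DMF, 0 °C to rt
Reagents that add atoms: none
Why: Williamson etherification: after deprotonation the oxygen of 1 displaces the primary allylic chloride of 2 (SN2), the carbinol C–O bond is never broken, and the configuration is carried over.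

Step 2
Reactants: 3 [1-(2-methylprop-2-en-1-yloxy)ethyl]benzene
Product: 4 [1-(2-methylprop-1-en-1-yloxy)ethyl]benzene
Conditions: KOt-Bu (substoichiometric), DMSO, 70 °C
Reagents that add atoms: none
Why: Base-mediated allyl-to-alkenyl ether isomerization: reversible deprotonation at the allylic OCH2 and reprotonation at the terminal carbon moves the double bond into conjugation with oxygen; the terminus carries two methyl groups, so no E/Z isomers arise, and the much less acidic benzylic C–H keeps the stereocentre intact.

Step 3
Reactants: 5 but-2-yn-1-ol
Product: 7 (Z)-3-iodobut-2-en-1-ol, via cyclic sodium alkenylalanate 6 (not isolated)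
Conditions: NaAlH2(OCH2CH2OMe)2, THF, 0 °C to rt; then I2, −78 to 0 °C
Reagents that add atoms: iodine, II
Why: Hydroxyl-directed trans-hydroalumination of the propargylic alcohol delivers hydride to C2 and aluminium to C3 within a five-membered ring, and iodinolysis of the C–Al bond with retention fixes the Z geometry (iodine cis to CH2OH).

Step 4
Reactants: 7 (Z)-3-iodobut-2-en-1-ol
Product: 8 benzyl (2Z)-3-iodobut-2-en-1-yl ether
Conditions: NaH, BnBr, n-Bu4NI (cat.), THF, 0 °C to rt
Reagents that add atoms: benzyl bromide, BrCc1ccccc1
Why: Williamson benzylation of the primary allylic hydroxyl under conditions too mild for dehydroiodination; a benzyl ether is preferred to a silyl ether at this oxygen because silicon could later migrate to the cis-disposed carbanion, alkoxide or enolate centres, and because benzyl leaves in the same hydrogenolysis as the auxiliary.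

Step 5
Reactants: 9 creosol (2-methoxy-4-methylphenol); 4 [1-(2-methylprop-1-en-1-yloxy)ethyl]benzene, whichever enantiomer leads to (1S,4R,7R)-11
Product: 11 (1S,4R,7R)-3,3-dimethoxy-5,8,8-trimethyl-7-(1-phenylethoxy)bicyclo[2.2.2]oct-5-en-2-one, via masked o-benzoquinone 10 (not isolated)
Conditions: PhI(OAc)2 (slow addition), 4 in excess (surplus recovered), MeOH, 0 °C to rt
Reagents that add atoms: methanol, CO
Why: Oxidative dearomatization of the guaiacol unit in methanol gives dienone 10, which is intercepted by the electron-rich alkene 4 in an inverse-demand Diels–Alder reaction: the nucleophilic CMe2 carbon (C4) bonds to C5, the δ-terminus of the dienone, and the oxygen-bearing C3 to C2; endo addition places the C3 oxygen syn to the new C1=C10 bridge; and the 1-phenylethyl group (s-trans enol ether enforced by the cis methyl, phenyl covering one face) biases the face of 4 and makes the two endo adducts diastereomers, so that 11 should be secured as one stereoisomer after chromatography.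

Step 6
Reactants: 8 benzyl (2Z)-3-iodobut-2-en-1-yl ether; 11 bicyclic ketone
Product: 13 (1S,2S,4R,7R)-2-[(2Z)-4-(benzyloxy)but-2-en-2-yl]-3,3-dimethoxy-5,8,8-trimethyl-7-(1-phenylethoxy)bicyclo[2.2.2]oct-5-en-2-ol, via alkenyllithium 12 (not isolated)
Conditions: 8, t-BuLi (2 equiv), Et2O, −78 °C; then 11, THF, −78 to −40 °C; H2O
Reagents that add atoms: none
Why: Iodine–lithium exchange proceeds with retention of the alkene geometry, and the alkenyllithium 12 adds to the non-enolizable α,α-dimethoxy ketone (1,2-addition) from the face of C7 next to the C1=C10 bridge, the other face being blocked by the C3–C4 bridge with H3 and a C4 methyl group, which sets C7 with the alkenyl group syn to the alkene bridge.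

Step 7
Reactants: 13 C7 alkenyl carbinol
Product: 16 cis-fused 11-benzyloxy-6,6-dimethoxy-3-(1-phenylethoxy)drima-1,7-dien-7-yl trifluoromethanesulfonate (C3–O, C10–CH3, C11 and H5 on one face), via potassium alkoxide 14 (not isolated), via potassium enolate 15 (not isolated)
Conditions: KN(SiMe3)2, 18-crown-6, THF, 0 °C to rt; then N-(5-chloropyridin-2-yl)bis(trifluoromethanesulfonyl)imide, −78 to 0 °C
Reagents that add atoms: N-(5-chloropyridin-2-yl)bis(trifluoromethanesulfonyl)imide, O=S(=O)(N(c1ccc(Cl)cn1)S(=O)(=O)C(F)(F)F)C(F)(F)F
Why: Deprotonation of the tertiary C7 hydroxyl gives the potassium alkoxide 14, whose charge (freed from its cation by 18-crown-6) accelerates a concerted [3,3] sigmatropic shift of the 1,5-diene C9=C8–C7–C2–C1=C10, in which C2–C7 breaks, C9–C10 forms and the C7=C8 enolate 15 results, and 15 is O-sulfonylated in the same flask to give 16. The closest known reaction type is the anionic oxy-Cope rearrangement of 2-alkenylbicyclo[2.2.2]oct-5-en-2-ols derived from masked o-benzoquinone Diels–Alder adducts, which gives cis-decalins. Ring B (C5–C10) is not closed by a cyclization; it is uncovered by the suprafacial–suprafacial sigmatropic reorganization through a boat-shaped six-centre transition state that the bicyclic frame enforces, driven by enolate formation and release of bicyclic strain. C10 is set by the frame: C9 can reach C10 only from the face of the C1=C10 bridge that lies over the C6–C7 bridge, so C9 ends cis to C6 (cis ring fusion) and the C10 methyl ends cis to the C3 oxygen and to H5. C9 is set by the Z geometry of C8=C9 in that boat, which puts C11 on the same face of ring B as the C10 methyl. The step needs the [3,3] path over a [1,3] shift or fragmentation and a regiodefined enolate capture; the syn arrangement of alkenyl group and C1=C10 bridge fixed in step 6 secures the first, and the fact that C7=C8 is the only enolate the shift can generate (C6 carries no hydrogen) secures the second.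

Step 8
Reactants: 16 enol triflate
Product: 17 cis-fused 11-benzyloxy-6,6-dimethoxy-3-(1-phenylethoxy)drima-1,7-diene
Conditions: Pd(OAc)2 (cat.), PPh3, HCO2H, n-Bu3N, DMF, 60 °C
Reagents that add atoms: none
Why: Palladium-catalysed transfer hydrogenolysis of an enol triflate: zerovalent palladium formed in the flask inserts into the C7–O bond, formate replaces triflate on the metal and loses CO2, and reductive elimination gives the C7–H alkene without moving C7=C8, while the amine buffer protects the ketal.

Step 9
Reactants: 17 diene
Product: 18 (3R,5R,9R,10S)-6,6-dimethoxydrim-7-ene-3,11-diol (cis-fused)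
Conditions: H2 (1 atm), Pd(OH)2/C, NaHCO3, EtOAc, rt
Reagents that add atoms: none
Why: Heterogeneous hydrogenation saturates the disubstituted C1=C2 bond and cleaves both benzylic C–O bonds (benzyl at O11, 1-phenylethyl at O3) by hydrogenolysis, whereas the trisubstituted C7=C8 bond, shielded by the C6 ketal and the C9 and C10 substituents, should not react at one atmosphere; no stereocentre is formed or touched.

Step 10
Reactants: 18 ketal diol
Product: 19 (3R,5R,9R,10S)-3,11-dihydroxydrim-7-en-6-one (cis-fused, H5 and C10–CH3 on one face)
Conditions: 0.5 M aq. HCl, THF, 0 °C to rt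
Reagents that add atoms: water, O
Why: Acid-catalysed hydrolysis of the allylic dimethyl ketal through the C6 oxocarbenium ion releases the ketone in conjugation with C7=C8, under conditions too mild to enolize C5 or C9.

Step 11
Reactants: 19 cis-fused enone diol
Product: 21 (3R,5S,9R,10S)-3,11-dihydroxydrim-7-en-6-one (trans-fused), via trilithium enolate 20 (not isolated)
Conditions: LiN(i-Pr)2 (3.5 equiv), THF, −78 to −40 °C; then AcOH, −78 °C
Reagents that add atoms: none
Why: Kinetic α′-deprotonation of the enone by the lithium amide (after both hydroxyls are deprotonated) gives the cross-conjugated C5=C6 enolate 20, and irreversible protonation at −78 °C takes place on the face of C5 opposite to the axial C10 and C4 methyl groups, which puts H5 trans to the C10 methyl (the trans ring fusion, also the more stable one) without exposing C9 to equilibrating base.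

Step 12
Reactants: 21 trans-fused enone diol; 22 umbelliferone (7-hydroxycoumarin)
Product: 23 ligupersin A
Conditions: PPh3, DIAD, THF, 0 °C to rt
Reagents that add atoms: none
Why: Mitsunobu etherification: PPh3/DIAD activate the unhindered primary C11 hydroxyl, which is displaced (SN2 at CH2, no stereocentre involved) by the acidic 7-hydroxyl of umbelliferone, while the secondary C3 hydroxyl next to the gem-dimethyl group is too hindered to compete.

**Compound list**

1 | 1-phenylethanol (single enantiomer; the structures do not show the hand of this auxiliary, free or bound) | CC(O)c1ccccc1 | starting material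
2 | 3-chloro-2-methylprop-1-ene | C=C(C)CCl | starting material
3 | [1-(2-methylprop-2-en-1-yloxy)ethyl]benzene | C=C(C)COC(C)c1ccccc1 | intermediate
4 | [1-(2-methylprop-1-en-1-yloxy)ethyl]benzene | CC(C)=COC(C)c1ccccc1 | intermediate
5 | but-2-yn-1-ol | CC#CCO | starting material
6 | sodium 2,2-bis(2-methoxyethoxy)-3-methyl-2,5-dihydro-1,2-oxaaluminol-2-uide (cyclic alkenylalanate, not isolated) | CC1=CCO[Al-]1(OCCOC)OCCOC.[Na+] | intermediate
7 | (Z)-3-iodobut-2-en-1-ol | OC/C=C(/C)I | intermediate
8 | benzyl (2Z)-3-iodobut-2-en-1-yl ether | c1ccccc1COC/C=C(/C)I | intermediate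
9 | creosol (2-methoxy-4-methylphenol) | COc1cc(C)ccc1O | starting material
10 | 6,6-dimethoxy-4-methylcyclohexa-2,4-dien-1-one (masked o-benzoquinone, not isolated) | COC1(OC)C=C(C)C=CC1=O | intermediate
11 | (1S,4R,7R)-3,3-dimethoxy-5,8,8-trimethyl-7-(1-phenylethoxy)bicyclo[2.2.2]oct-5-en-2-one (C7 ketone, C6 ketal, C3 oxygen syn to the C1=C10 bridge) | O=C1[C@H]2C=C(C)[C@H](C(C)(C)[C@@H]2OC(C)c2ccccc2)C1(OC)OC | intermediate
12 | [(2E)-4-(benzyloxy)but-2-en-2-yl]lithium (Li cis to CH2OBn, not isolated) | c1ccccc1COC/C=C(/C)[Li] | intermediate
13 | (1S,2S,4R,7R)-2-[(2Z)-4-(benzyloxy)but-2-en-2-yl]-3,3-dimethoxy-5,8,8-trimethyl-7-(1-phenylethoxy)bicyclo[2.2.2]oct-5-en-2-ol (alkenyl group syn to the C1=C10 bridge) | c1ccccc1COC/C=C(/C)[C@@]1(O)[C@H]2C=C(C)[C@H](C(C)(C)[C@@H]2OC(C)c2ccccc2)C1(OC)OC | intermediate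
14 | potassium C7 alkoxide of 13 (not isolated) | [K+].c1ccccc1COC/C=C(/C)[C@@]1([O-])[C@H]2C=C(C)[C@H](C(C)(C)[C@@H]2OC(C)c2ccccc2)C1(OC)OC | intermediate
15 | potassium C7=C8 enolate of cis-fused 11-benzyloxy-6,6-dimethoxy-3-(1-phenylethoxy)drim-1-en-7-one (not isolated) | [K+].CC1=C([O-])C(OC)(OC)[C@H]2C(C)(C)[C@H](OC(C)c3ccccc3)C=C[C@@]2(C)[C@@H]1COCc1ccccc1 | intermediate
16 | cis-fused 11-benzyloxy-6,6-dimethoxy-3-(1-phenylethoxy)drima-1,7-dien-7-yl trifluoromethanesulfonate (C3–O, C10–CH3, C11, H5 on one face) | CC1=C(OS(=O)(=O)C(F)(F)F)C(OC)(OC)[C@H]2C(C)(C)[C@H](OC(C)c3ccccc3)C=C[C@@]2(C)[C@@H]1COCc1ccccc1 | intermediate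
17 | cis-fused 11-benzyloxy-6,6-dimethoxy-3-(1-phenylethoxy)drima-1,7-diene (same relative configuration as 16) | CC1=CC(OC)(OC)[C@H]2C(C)(C)[C@H](OC(C)c3ccccc3)C=C[C@@]2(C)[C@@H]1COCc1ccccc1 | intermediate
18 | (3R,5R,9R,10S)-6,6-dimethoxydrim-7-ene-3,11-diol (cis-fused) | CC1=CC(OC)(OC)[C@H]2C(C)(C)[C@H](O)CC[C@@]2(C)[C@@H]1CO | intermediate
19 | (3R,5R,9R,10S)-3,11-dihydroxydrim-7-en-6-one (cis-fused) | CC1=CC(=O)[C@H]2C(C)(C)[C@H](O)CC[C@@]2(C)[C@@H]1CO | intermediate
20 | trilithium salt of 19: C5=C6 enolate with C3 and C11 alkoxides (not isolated) | [Li+].[Li+].[Li+].CC1=CC([O-])=C2C(C)(C)[C@H]([O-])CC[C@@]2(C)[C@@H]1C[O-] | intermediate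
21 | (3R,5S,9R,10S)-3,11-dihydroxydrim-7-en-6-one (trans-fused) | CC1=CC(=O)[C@@H]2C(C)(C)[C@H](O)CC[C@@]2(C)[C@@H]1CO | intermediate
22 | umbelliferone (7-hydroxycoumarin) | O=c1ccc2ccc(O)cc2o1 | starting material
23 | ligupersin A, 7-{[(3R,5S,9R,10S)-3-hydroxy-6-oxodrim-7-en-11-yl]oxy}coumarin | CC1=CC(=O)[C@@H]2C(C)(C)[C@H](O)CC[C@@]2(C)[C@@H]1COc1ccc2ccc(=O)oc2c1 | target

**Step count**

Total: 12 steps. Longest linear sequence: 10 steps (steps 1, 2, 5, 6, 7, 8, 9, 10, 11, 12).

**Steps most likely to fail**

1. Step 5. The transient dienone 10 may dimerize faster than it is intercepted by the hindered, trisubstituted enol ether 4; the enol ether may also be consumed by acid-promoted addition of methanol, and face discrimination by the auxiliary may be weak. The fallback sets out from 9 and comes back at 11. Creosol 9 is oxidized with PhI(OAc)2 in MeOH without a trap, so that 10 dimerizes to the tricyclic endo dimer 3,3,10,10-tetramethoxy-7,11-dimethyltricyclo[6.2.2.0(2,7)]dodeca-5,11-diene-4,9-dione F1, which is isolated; its structure is written by analogy with dimers of this class. Heating the dimer with an excess of 4 in mesitylene at about 220 °C in a sealed tube should release 10 by retro-Diels–Alder reaction at a low stationary concentration in an aprotic, acid-free medium. Cross-cycloaddition with the large excess of 4 should then dominate and give 11 after chromatography.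

2. Step 7. The shift must join a fully substituted C10 to a branched C9 through a boat in which C11 points toward the C5/C6 region, so it may be slow. The hindered, fully substituted enolate may then be sulfonylated incompletely or protonated adventitiously in the crown-ether medium. The fallback sets out from 13 and comes back at 16 by separating the two events. The rearrangement alone is run with KN(SiMe3)2 and 18-crown-6 in THF and quenched with aq. NH4Cl to give the cis-fused C7 ketone, 11-benzyloxy-6,6-dimethoxy-3-(1-phenylethoxy)drim-1-en-7-one F2, as a C8 epimer mixture that converges later. After purification the same enolate is regenerated with KN(SiMe3)2 in THF at −78 °C (C8–H is the only α-hydrogen, C6 has none) and sulfonylated with PhNTf2 to give 16.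

3. Step 11. H5 of the cis-fused ketone is flanked by the C4 and C10 methyl groups, so kinetic deprotonation may be slow and may divert to the C12 methyl (γ′ position). That would give an extended dienolate, which is protonated without change at C5 or with deconjugation. The fallback sets out from 19 and comes back at 21, and gives up kinetic control. Compound 19 is equilibrated with DBU in toluene at 60 °C, a reversible enolization that forms no alkoxide and relies on the thermodynamic preference for the trans ring fusion; any deconjugated isomer returns to the enone under the same conditions. The reaction is stopped once C5 has equilibrated, so that C9 is exposed as briefly as possible. No new compound is made.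

Further compounds
F1 | step 5 | 3,3,10,10-tetramethoxy-7,11-dimethyltricyclo[6.2.2.0(2,7)]dodeca-5,11-diene-4,9-dione (endo dimer of 10, racemic, relative configuration shown) | O=C1C(OC)(OC)[C@@H]2C(C)=C[C@H]1[C@@]1(C)C=CC(=O)C(OC)(OC)[C@@H]21
F2 | step 7 | cis-fused 11-benzyloxy-6,6-dimethoxy-3-(1-phenylethoxy)drim-1-en-7-one (both C8 epimers) | CC1C(=O)C(OC)(OC)[C@H]2C(C)(C)[C@H](OC(C)c3ccccc3)C=C[C@@]2(C)[C@@H]1COCc1ccccc1
F0 | step 11 | none | none
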